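**Retrosynthetic overview**
1. The C8 ester and the C8 configuration come from a Mitsunobu inversion of a 1,3-anti diol with 3,4,5-trimethoxybenzoic acid; the ten-membered ring is closed last by ring-closing metathesis at C1=C10.
2. C6–C7 and C8–C9 come from an L-proline anti-aldol of an epoxy aldehyde with 3-methylbutanal, then a chelation-controlled methallyl Grignard addition.
3. The oxirane (first ring formed) comes from Sharpless epoxidation of (2Z)-3-methylhepta-2,6-dien-1-ol.
4. Key step: that Z-allylic alcohol comes from Birch dearomatization of 4-methylanisole. The six-membered ring holds the trisubstituted olefin cis, and a regioselective Baeyer–Villiger scission then opens the ring.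
5. Ring order: oxirane (step 4), then the ten-membered carbocycle (step 9).

Assumption: the SMILES is read literally, i.e. (Z)-C1=C10 olefin, cis-oxirane, (4S,5R,6R,7S,8R); locants C1–C10 are the ring carbons of the target (C4/C5 oxirane, C6 carbinol, C7 isopropyl carbon, C8 ester carbon, methyl on C10).

**Route**

Step 1
Reactants: 1 4-methylanisole
Product: 3 4-methylcyclohex-3-en-1-one, via 1-methoxy-4-methylcyclohexa-1,4-diene 2 (not isolated)
Conditions: Li, NH3(l), THF, t-BuOH, −78 °C; H2O work-up; crude 2 then (CO2H)2 (cat.), THF/H2O, 20 °C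
Reagents that add atoms: water, O
Why: Birch reduction breaks the aromatic ring to the 2,5-dihydroanisole and mild enol ether hydrolysis gives the β,γ-unsaturated ketone without conjugation, so the future C4=C5 trisubstituted olefin is locked cis inside a six-membered ring.

Step 2
Reactants: 3 4-methylcyclohex-3-en-1-one
Product: 4 5-methyl-4,7-dihydro-3H-oxepin-2-one
Conditions: Me3SiOOSiMe3, Me3SiOTf (cat.), CH2Cl2, −40 °C
Reagents that add atoms: bis(trimethylsilyl) peroxide, C[Si](C)(C)OO[Si](C)(C)C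
Why: Baeyer–Villiger oxidation in which the allylic methylene migrates in preference to the plain methylene and the silyl peroxide does not epoxidise the olefin, so oxygen is placed on the future C6 and the ring-derived Z geometry is kept.

Step 3
Reactants: 4 5-methyl-4,7-dihydro-3H-oxepin-2-one
Product: 6 (2Z)-3-methylhepta-2,6-dien-1-ol, via lactol 5 (not isolated)
Conditions: i-Bu2AlH, CH2Cl2, −78 °C; then Ph3P=CH2 (from Ph3PCH3Br, KN(SiMe3)2), THF, −78 → 20 °C; H2O
Reagents that add atoms: methyltriphenylphosphonium bromide, C[P+](c1ccccc1)(c1ccccc1)c1ccccc1.[Br-]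
Why: Partial lactone reduction to the lactol followed by Wittig methylenation of its open hydroxy-aldehyde form installs the terminal vinyl group (C1) and frees the Z-allylic alcohol without touching the olefin geometry.

Step 4
Reactants: 6 (2Z)-3-methylhepta-2,6-dien-1-ol
Product: 7 [(2R,3S)-3-(but-3-en-1-yl)-3-methyloxiran-2-yl]methanol
Conditions: Ti(OiPr)4 (10 mol %), D-(−)-diisopropyl tartrate (12 mol %), t-BuOOH, 4 Å sieves, CH2Cl2, −20 °C
Reagents that add atoms: tert-butyl hydroperoxide, CC(C)(C)OO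
Why: Sharpless asymmetric epoxidation of the primary allylic alcohol, where the D-(−)-tartrate ligand delivers oxygen to the face giving the (2R,3S) cis-oxirane (target C4 S, C5 R) and the isolated vinyl group is inert.

Step 5
Reactants: 7 [(2R,3S)-3-(but-3-en-1-yl)-3-methyloxiran-2-yl]methanol
Product: 8 (2S,3S)-3-(but-3-en-1-yl)-3-methyloxirane-2-carbaldehyde
Conditions: PhI(OAc)2, TEMPO (10 mol %), CH2Cl2, 20 °C
Reagents that add atoms: none
Why: TEMPO-mediated oxidation stops at the aldehyde under non-basic conditions, so the oxirane and both of its stereocentres are untouched (the descriptor at the aldehyde-bearing carbon changes only because of CIP priorities).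

Step 6
Reactants: 8 (2S,3S)-3-(but-3-en-1-yl)-3-methyloxirane-2-carbaldehyde, 9 3-methylbutanal
Product: 10 (2S,3R)-3-[(2R,3S)-3-(but-3-en-1-yl)-3-methyloxiran-2-yl]-3-hydroxy-2-(propan-2-yl)propanal
Conditions: L-proline (20 mol %), DMF, 4 °C, 9 added by syringe pump
Reagents that add atoms: none
Why: Proline enamine cross-aldol (List–Houk transition state) with 9 as the only enolisable partner gives the anti aldol, the catalyst setting C7 (S) and C6 (R) in a sense matched with Felkin–Anh attack anti to the oxirane C–O bond.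

Step 7
Reactants: 10 (2S,3R)-3-[(2R,3S)-3-(but-3-en-1-yl)-3-methyloxiran-2-yl]-3-hydroxy-2-(propan-2-yl)propanal, 11 (2-methylprop-2-en-1-yl)magnesium chloride
Product: 12 (1R,2R,3S)-1-[(2R,3S)-3-(but-3-en-1-yl)-3-methyloxiran-2-yl]-5-methyl-2-(propan-2-yl)hex-5-ene-1,3-diol
Conditions: 11 (2.5 equiv), THF, −78 °C; then H2O
Reagents that add atoms: none
Why: Chelation-controlled Grignard addition in which the magnesium alkoxide of the C6 hydroxyl ties the aldehyde into a six-membered chelate and axial attack (also the Felkin–Anh sense) gives the 1,3-anti diol, the C8 (S) epimer that is deliberately opposite to the target.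

Step 8
Reactants: 12 (1R,2R,3S)-1-[(2R,3S)-3-(but-3-en-1-yl)-3-methyloxiran-2-yl]-5-methyl-2-(propan-2-yl)hex-5-ene-1,3-diol, 13 3,4,5-trimethoxybenzoic acid
Product: 14 (1R,2S,3R)-1-[(2R,3S)-3-(but-3-en-1-yl)-3-methyloxiran-2-yl]-1-hydroxy-5-methyl-2-(propan-2-yl)hex-5-en-3-yl 3,4,5-trimethoxybenzoate
Conditions: 13 (1.5 equiv), PBu3, 1,1'-(azodicarbonyl)dipiperidine (ADDP), toluene, 0 → 50 °C
Reagents that add atoms: none
Why: Mitsunobu esterification in which the less hindered C8 hydroxyl is activated and displaced by the carboxylate with inversion, which installs the aroyl group and corrects C8 to (R) in one operation while the more hindered oxirane-flanked C6 hydroxyl stays free.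

Step 9
Reactants: 14 (1R,2S,3R)-1-[(2R,3S)-3-(but-3-en-1-yl)-3-methyloxiran-2-yl]-1-hydroxy-5-methyl-2-(propan-2-yl)hex-5-en-3-yl 3,4,5-trimethoxybenzoate
Product: 15 (1(10)Z,4S,5R,6R,7S,8R)-4,5-epoxy-6-hydroxygermacr-1(10)-en-8-yl 3,4,5-trimethoxybenzoate
Conditions: second-generation Grubbs catalyst [RuCl2(=CHPh)(PCy3)(H2IMes)] (10 mol %), toluene (1 mM), 80 °C
Reagents that add atoms: none
Why: Ring-closing metathesis joins the vinyl carbon C1 to the 1,1-disubstituted carbon C10 with loss of ethene, and in a ten-membered ring the trisubstituted olefin closes with the two ring methylenes cis, which is the required (Z) geometry.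

**Compound list**
1 | 4-methylanisole (1-methoxy-4-methylbenzene) | COc1ccc(C)cc1 | starting material
2 | 1-methoxy-4-methylcyclohexa-1,4-diene | COC1=CCC(C)=CC1 | intermediate
3 | 4-methylcyclohex-3-en-1-one | CC1=CCC(=O)CC1 | intermediate
4 | 5-methyl-4,7-dihydro-3H-oxepin-2-one (seven-membered allylic lactone, ring olefin cis) | CC1=CCOC(=O)CC1 | intermediate
5 | 5-methyl-2,3,4,7-tetrahydrooxepin-2-ol (lactol, racemic at the hemiacetal carbon) | CC1=CCOC(O)CC1 | intermediate
6 | (2Z)-3-methylhepta-2,6-dien-1-ol | OC/C=C(C)\CCC=C | intermediate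
7 | [(2R,3S)-3-(but-3-en-1-yl)-3-methyloxiran-2-yl]methanol | C=CCC[C@]1(C)O[C@@H]1CO | intermediate
8 | (2S,3S)-3-(but-3-en-1-yl)-3-methyloxirane-2-carbaldehyde | C=CCC[C@]1(C)O[C@@H]1C=O | intermediate
9 | 3-methylbutanal | CC(C)CC=O | starting material
10 | (2S,3R)-3-[(2R,3S)-3-(but-3-en-1-yl)-3-methyloxiran-2-yl]-3-hydroxy-2-(propan-2-yl)propanal | C=CCC[C@]1(C)O[C@@H]1[C@H](O)[C@@H](C=O)C(C)C | intermediate
11 | (2-methylprop-2-en-1-yl)magnesium chloride | CC(=C)C[Mg]Cl | starting material
12 | (1R,2R,3S)-1-[(2R,3S)-3-(but-3-en-1-yl)-3-methyloxiran-2-yl]-5-methyl-2-(propan-2-yl)hex-5-ene-1,3-diol | C=CCC[C@]1(C)O[C@@H]1[C@H](O)[C@H](C(C)C)[C@@H](O)CC(C)=C | intermediate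
13 | 3,4,5-trimethoxybenzoic acid | COc1cc(C(=O)O)cc(OC)c1OC | starting material
14 | (1R,2S,3R)-1-[(2R,3S)-3-(but-3-en-1-yl)-3-methyloxiran-2-yl]-1-hydroxy-5-methyl-2-(propan-2-yl)hex-5-en-3-yl 3,4,5-trimethoxybenzoate | C=CCC[C@]1(C)O[C@@H]1[C@H](O)[C@H](C(C)C)[C@H](OC(=O)c2cc(OC)c(OC)c(OC)c2)CC(C)=C | intermediate
15 | (1(10)Z,4S,5R,6R,7S,8R)-4,5-epoxy-6-hydroxygermacr-1(10)-en-8-yl 3,4,5-trimethoxybenzoate | COc1cc(C(=O)O[C@@H]2C/C(C)=C\CC[C@]3(C)O[C@@H]3[C@H](O)[C@@H]2C(C)C)cc(OC)c1OC | target

**Step count and risks**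

Total steps: 9. Longest linear sequence: 9 steps (1 → 15); compounds 9, 11 and 13 are purchased.

Steps most likely to fail:

Step 2 (Baeyer–Villiger: the wrong methylene may migrate, or the olefin may be oxidised or moved into conjugation). The fallback sets out from 3 and comes back at 5. Compound 3 is deprotonated at the doubly activated methylene (LiN(i-Pr)2, THF, −78 °C) and the dienolate is hydroxylated there with 3-phenyl-2-(phenylsulfonyl)oxaziridine to give racemic 2-hydroxy-4-methylcyclohex-3-en-1-one F1. Cleavage of this α-hydroxy ketone with Pb(OAc)4 in MeOH/benzene gives methyl (4Z)-4-methyl-6-oxohex-4-enoate F2, the olefin geometry again being fixed by the ring. NaBH4/CeCl3 in MeOH at −78 °C reduces only the enal to methyl (4Z)-6-hydroxy-4-methylhex-4-enoate F3. i-Bu2AlH at −78 °C then turns the ester of F3 into lactol 5, which is methylenated as in step 3.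

Step 8 (Mitsunobu at a hindered secondary carbinol with a weakly acidic benzoic acid; possible reaction at C6–OH or elimination). The fallback sets out from 12 and comes back at 14. ClCH2SO2Cl and pyridine in CH2Cl2 at −20 °C sulfonylate the less hindered C8 hydroxyl to give (1R,2S,3S)-1-[(2R,3S)-3-(but-3-en-1-yl)-3-methyloxiran-2-yl]-1-hydroxy-5-methyl-2-(propan-2-yl)hex-5-en-3-yl chloromethanesulfonate F4. Caesium 3,4,5-trimethoxybenzoate (from 13 and Cs2CO3) with 18-crown-6 in toluene at 80 °C displaces the sulfonate with inversion to give 14.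

Step 9 (closing a ten-membered ring on a 1,1-disubstituted olefin; dimerisation or no turnover; highest risk). The fallback sets out from 10 and comes back at 15, closing the same C1–C10 bond by carbonyl addition instead of metathesis. Aldehyde 10 with 2,3-dibromopropene and In powder in THF/H2O (chelation-controlled Barbier addition, same 1,3-anti sense as step 7) gives (1R,2R,3S)-5-bromo-1-[(2R,3S)-3-(but-3-en-1-yl)-3-methyloxiran-2-yl]-2-(propan-2-yl)hex-5-ene-1,3-diol F5. Mitsunobu esterification with 13 under the step 8 conditions gives the inverted ester (1R,2S,3R)-5-bromo-1-[(2R,3S)-3-(but-3-en-1-yl)-3-methyloxiran-2-yl]-1-hydroxy-2-(propan-2-yl)hex-5-en-3-yl 3,4,5-trimethoxybenzoate F6. OsO4 (cat.)/NaIO4 with 2,6-lutidine in dioxane/H2O cleaves only the electron-rich terminal vinyl group to give (1R,2S,3R)-5-bromo-1-hydroxy-1-[(2R,3S)-3-methyl-3-(3-oxopropyl)oxiran-2-yl]-2-(propan-2-yl)hex-5-en-3-yl 3,4,5-trimethoxybenzoate F7. CrCl2 with NiCl2 (cat.) in DMSO at high dilution (Nozaki–Hiyama–Kishi) closes the ring to (4S,5R,6R,7S,8R)-4,5-epoxy-1,6-dihydroxygermacr-10(14)-en-8-yl 3,4,5-trimethoxybenzoate F8, a mixture at the new C1 carbinol that does not matter. Finally 2-nitrobenzenesulfonylhydrazide, PPh3 and diethyl azodicarboxylate in THF (−30 → 20 °C, Myers reductive 1,3-transposition through the allylic diazene) move the exocyclic methylene into the ring as the C1=C10 olefin and turn the former methylene into the C10 methyl group, giving 15.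

**Further compounds**
F1 | step 2 | 2-hydroxy-4-methylcyclohex-3-en-1-one (racemic) | CC1=CC(O)C(=O)CC1
F2 | step 2 | methyl (4Z)-4-methyl-6-oxohex-4-enoate | COC(=O)CC/C(C)=C\C=O
F3 | step 2 | methyl (4Z)-6-hydroxy-4-methylhex-4-enoate | COC(=O)CC/C(C)=C\CO
F4 | step 8 | (1R,2S,3S)-1-[(2R,3S)-3-(but-3-en-1-yl)-3-methyloxiran-2-yl]-1-hydroxy-5-methyl-2-(propan-2-yl)hex-5-en-3-yl chloromethanesulfonate | C=CCC[C@]1(C)O[C@@H]1[C@H](O)[C@H](C(C)C)[C@@H](OS(=O)(=O)CCl)CC(C)=C
F5 | step 9 | (1R,2R,3S)-5-bromo-1-[(2R,3S)-3-(but-3-en-1-yl)-3-methyloxiran-2-yl]-2-(propan-2-yl)hex-5-ene-1,3-diol | C=CCC[C@]1(C)O[C@@H]1[C@H](O)[C@H](C(C)C)[C@@H](O)CC(Br)=C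
F6 | step 9 | (1R,2S,3R)-5-bromo-1-[(2R,3S)-3-(but-3-en-1-yl)-3-methyloxiran-2-yl]-1-hydroxy-2-(propan-2-yl)hex-5-en-3-yl 3,4,5-trimethoxybenzoate | C=CCC[C@]1(C)O[C@@H]1[C@H](O)[C@H](C(C)C)[C@H](OC(=O)c2cc(OC)c(OC)c(OC)c2)CC(Br)=C
F7 | step 9 | (1R,2S,3R)-5-bromo-1-hydroxy-1-[(2R,3S)-3-methyl-3-(3-oxopropyl)oxiran-2-yl]-2-(propan-2-yl)hex-5-en-3-yl 3,4,5-trimethoxybenzoate | O=CCC[C@]1(C)O[C@@H]1[C@H](O)[C@H](C(C)C)[C@H](OC(=O)c2cc(OC)c(OC)c(OC)c2)CC(Br)=C
F8 | step 9 | (4S,5R,6R,7S,8R)-4,5-epoxy-1,6-dihydroxygermacr-10(14)-en-8-yl 3,4,5-trimethoxybenzoate (both C1 epimers) | COc1cc(C(=O)O[C@@H]2CC(=C)C(O)CC[C@]3(C)O[C@@H]3[C@H](O)[C@@H]2C(C)C)cc(OC)c1OC
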